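Substrate was left over in this flask: 56% still stood at 120 h, beside 44% target, and the two summed to 100%. The partner charged came to 60.0% of the substrate.

| setting | spring | summer | flask |
|---|---|---|---|
| substrate | 38 mM | 38 mM | 38 mM |
| partner | 22.8 mM | 15 mM | 22.8 mM |
| protic impurity | 38 mM | 38 mM | 38.0 mM |
| temperature | −20 °C | −25 °C | −20 °C |
| remark | the very flask that is asked about, followed so far | run made earlier |  |
| time |  |  | 8.0 d |

- spring (time / h: target / %, substrate / %): 10.0: 10, 67; 30.0: 24, 63; 48.0: 36, 62; 72.0: 40, 59; 120: 44, 56
- summer (time / h: target / %, substrate / %): 2.00: 1, 93; 5.00: 0, 89; 10.0: 2, 81; 15.0: 5, 83; 20.0: 7, 78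

(standard deviation of a reading: 2 percentage points)

- Wednesday's: at 8.0 d add partner, 100% of the amount charged, then wait 4.0 d
- Friday's: at 8.0 d raise the temperature by 15 K, then wait 4.0 d
- Monday's: at 8.0 d take out 90% of the target then present, then wait 4.0 d
- Saturday's: change nothing and wait 4.0 d more

- target that was removed still counts
- the analysis behind the earlier runs scatters by 2 percentage points, standard deviation
- on the list of suspects stand: partner + protic impurity -> quenched reagent; intermediate -> target; substrate + partner <-> intermediate
- additions bring no volume worth counting

* target, in percent of the substrate first charged, at 8.0 d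
* the remedy with the largest gain of target, or "none" below 2 percentage points (Wednesday's / Friday's / Monday's / Saturday's / none)
* target present, with what was taken out counted in, in percent of the substrate first charged, after Wednesday's
* target present, with what was taken out counted in, in percent of the substrate first charged, after Saturday's

I read this flask as a ladder of time scales. The first rung took hours. By 10.0 h substrate read 67% and target 10%, so I put about 23.0% in the intermediate. The next rung took tens of hours. That gap read 2.00% at 48.0 h, within the scatter of the readings, and target climbed. On the last rung the readings slowed: from 72.0 h to 120 h substrate fell by 3 percentage points.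

I treated partner as the limiting reagent and booked what target did not account for to the protic impurity. That gave me one price, the partner toll 0.364: partner lost to protic impurity per partner that became target.

toll = (22.8 mM − 16.7 mM) / 16.7 mM = 0.364

Protic impurity and substrate compete for partner, so I let the toll follow their ratio. Waiting, warming and removal bring no partner, so I expected about 44% at 8.0 d and no real gain from them. For Wednesday's dose I took substrate at 56% and protic impurity at 84.0% of its charge.

toll at the dose = 0.364 × 84.0% / 56% = 0.545

gain = 60.0% / (1 + 0.545) = 39 points

I called that a little high, since substrate thins as the dose reacts.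

The forecast said 45% now, Wednesday's as the remedy, 77% after it and 46% after Saturday's, in the words “The stall therefore comes from lack of partner”.

The flask gave 43.2% at 8.0 d, 75.1% after Wednesday's and 43.3% after Saturday's. Wednesday's gained 32 points, more than the others, but less than my reckoned gain.

    partner + protic impurity → quenched reagent (k = 0.390 M⁻¹ h⁻¹, Ea = 50.0 kJ mol⁻¹)
    intermediate → target (k = 0.0640 h⁻¹, Ea = 92.0 kJ mol⁻¹)
    substrate + partner ⇌ intermediate (K = 29.0 M⁻¹, k = 4.70 M⁻¹ h⁻¹, Ea = 42.0 kJ mol⁻¹, ΔH = −28.0 kJ mol⁻¹)
    (constants at −20 °C)

In this flask, the step from substrate and partner to intermediate had half of its turnover up to 8.0 d behind it by 4.37 h, and the step from intermediate to target followed, with 44% of its turnover up to 8.0 d done at 19.2 h. At 96.0 h partner stood at 3.22% of its charge and intermediate at 1.02% of the substrate charged, and from then until 8.0 d target rose from 41.1% to 43.2%. The toll on that target gives 5.97 mM of quenched reagent, and the flask held 6.33 mM at 192 h.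

Take the neighbour with 65 mM of protic impurity. Scaled with the protic impurity, my toll becomes 0.622, which gives 37.0% target. The computed neighbour holds 36.6% at 8.0 d.

The earlier runs and the new flask stem from a simulated flask with constants of no real substance, and the scatter is random.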